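## Structural features

The target is a diarylmethane: two hexasubstituted benzene rings joined through a single CH2 group. Ring A is an acylphloroglucinol with butanoyl at C1, hydroxyls at C2, C4 and C6, a 3-methylbut-2-enyl (prenyl) group at C3 and the bridge at C5. Ring B carries the bridge at C1', hydroxyls at C2' and C4', an acetyl group between them at C3', a methyl group at C5' and the only methyl ether at C6', para to the acetyl carbon. There is no stereocentre, so no stereocentres adjoin, and the only alkene is the prenyl double bond, which has no geometric isomers. Fragile features are the prenyl group (acid closes it onto a neighbouring phenol to give a chroman), the electron-rich polyphenol rings (oxidation, over-alkylation) and the CH2 bridge between two oxygenated rings, which strong acid or hot alkali can cut or scramble. The real difficulty is regiochemical: ring B has no free position, and one of its three similar oxygens must end as a methyl ether while the other two end as free phenols. The key step exploits the fact that O-C2', O-C4' and O-C6' are mutually meta and all ortho or para to C3'. A 2,4,6-trifluorobenzonitrile therefore maps onto ring B with the nitrile carbon as the future acetyl carbon, all three C–O bonds come from fluoride displacement, and the oxygens are told apart afterwards by their distance from the carbonyl.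

## Logic of the disconnections

19 is cut at the bond between ring A C3 and the allylic CH2, giving 17 and 18. The prenyl group is the most acid-sensitive part, so it must enter after every Lewis-acid step. The forward step must alkylate carbon rather than oxygen, and only once; ring B offers no free carbon, which helps.

17 is cut at the aryl–carbonyl bond of ring A, giving 15 and 16. Ring A of 15 is a free phloroglucinol with two equivalent open positions, so no regiochemical question arises. The forward acylation must not break the CH2 bridge.

15 is traced back to 14 by re-forming three O–benzyl bonds on ring A and two O–methyl bonds on ring B. This turns five phenols into ethers that tolerate organometallic and basic steps. The forward step must remove the two methyl groups flanking the acetyl group and spare the one para to it.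

14 is cut at the acetyl C–CH3 bond, giving 12 (through 13) and a methyl nucleophile. The nitrile is the latent acyl group and is also the activating group the next disconnection needs. The forward addition has to reach a nitrile carbon flanked by two methoxy groups.

12 is cut at its three aryl–oxygen bonds on ring B, giving 8 and 9. This removes all the oxygen functionality of ring B in one operation and leaves a precursor whose substitution pattern is fixed by C–F directed metalation. The forward step must replace all three fluorides without attacking the nitrile or the benzylic CH2.

8 is traced back to 7 by adding a hydroxyl at the bridge carbon. 7 is the direct product of a carbonyl addition, and the forward deoxygenation is helped by ring A, which stabilises the benzylic cation.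

7 is cut at the bond between the bridge carbon and ring B, giving 3 (as its metalated form 6) and 5. The bridge carbon comes from an aldehyde, and the only remaining C–H of 3 lies between two fluorines, so the site of metalation is unambiguous. The forward addition must outrun decomposition of the fluorinated aryl anion.

5 is traced back to 4 by removing three benzyl groups. Benzyl is chosen because it survives acid, alkoxide and Grignard steps and leaves together with the ring B methyl groups in one operation.

3 is cut at the aryl–methyl bond, giving 1 (as 2) and a methyl electrophile. The C–H between two fluorines of 1 is the most acidic, so the methyl group is placed where ring B needs it.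

## Other disconnections considered

Alternative 1: The cut is the ring A bond between the butanoyl-bearing carbon and its hydroxylated neighbour, so ring A is folded from the open-chain triketo ester A2. In the forward key step a magnesium alkoxide base would generate the C6 carbanion of A2 (flanked by the C5 and C7 ketones), which attacks the C1 ester in a Claisen-type closure; enolisation then gives the acylphloroglucinol A1.
- In its favour: ring A arrives already acylated at the correct carbon, and the bridge is never exposed to a Friedel–Crafts step. On both points it is better than steps 7 and 8 of the chosen plan. From A1 only debenzylation and prenylation remain, a shorter endgame than the four steps after 12.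
- Against it: A2 is a 2-substituted triketo ester with many tautomers and several competing closures (aldol closure from C2 onto C7, lactonisation to a hydroxypyrone). The ester under attack sits next to a carbon carrying a very bulky, fully substituted benzyl group.
- Comparison: the hexasubstituted ring B must still be built by a separate sequence, so the hardest regiochemical problem is left untouched. The chosen plan faces no regiochemical choice in its key step, whereas the alternative depends on one enolate winning among several. Overall the alternative is expected to be longer. Both plans end with the same late C-prenylation and are equal there.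

Alternative 2: The cut removes the aryl–carbonyl and the adjacent aryl–oxygen bond of ring A at once. In the forward key step a fluoride source would release an aryne from the silyl triflate A4. Butanoic acid A5 would add through oxygen at the aryne carbon remote from the methoxymethoxy group; the resulting aryl anion would attack the ester carbonyl and open to the ortho-hydroxyaryl ketone A3.
- In its favour: the conditions are almost neutral, ketone and phenol are placed in one step with an orientation set by the distortion of the alkoxy-substituted aryne, and no Lewis acid comes near the bridge. On that point it is better than step 8.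
- Against it: A4 is an ortho-silyl aryl triflate on a pentasubstituted ring that already carries the bridge and the complete ring B, so its preparation would be long. The aryl anion can be protonated by A5 before it acylates, which would give only an aryl ester. The methoxymethyl groups then need acid removal before prenylation.
- Comparison: ring B must again come from elsewhere. The regiocontrol of the insertion is as good as the regio-indifference of step 5, but the number of steps is clearly higher and the key intermediate much harder to reach than 8.

Alternative 3: The cut removes two ring B bonds, from the new phenol carbon to the methyl-bearing carbon and from the methoxy-bearing carbon to the bridge-bearing carbon. In the forward key step the cyclobutenone A7 is heated with the ynol ether A8. Four-electron ring opening to a vinylketene, cycloaddition with A8, a second ring opening and six-electron electrocyclisation would give the phenol A6.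
- In its favour: ring B is assembled convergently under neutral thermal conditions with four substituents placed unambiguously. The three oxygens are different from the outset, and the methoxy group the target keeps is born as such. On oxygen differentiation it is better than the chosen plan, which relies on chelation in step 7.
- Against it: A6 lacks the acetyl group. The last ring B position would have to be acylated in the presence of ring A, which is more nucleophilic and has two open positions, and the ethyl ether must later be cleaved beside the methyl ether. Neither A7 nor A8 is a catalogue compound, and A8 is volatile and sensitive.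
- Comparison: in the chosen plan the acetyl carbon is present from compound 1 as the nitrile carbon, which also drives the key step, so the chosen plan is ahead on the acyl group and on step count.

Key step: step 5

Remarks on the chemistry:
- Ring A is the butanoyl/prenyl ring and ring B the acetyl/methyl/methoxy ring; primed locants refer to ring B with the bridge carbon as C1'.
- Structure check: in 8 and 12 the nitrile carbon lies between two C–F (C–OMe) carbons and para to the third. This reproduces the acetyl group of the target flanked by two hydroxyls and para to the methoxy group, so no structure needed correction.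
- Benzyl is kept on ring A because it survives steps 4 to 6 and leaves in the same operation that frees the ring B phenols.
- The order in which the three fluorides of 8 leave is not controlled and does not matter. 10 and 11 are drawn for the order C4, C2, C6; every other order converges on 12.

## Route

Step 1
Reactants: 1 2,4,6-trifluorobenzonitrile
Product: 3 2,4,6-trifluoro-3-methylbenzonitrile, via aryllithium 2 (not isolated)
Conditions: LiN(iPr)2 (1.05 equiv), THF, -78 °C; then MeI (3 equiv), -78 → -30 °C
Reagents that add atoms: iodomethane, CI
Why: The ring C–H between two fluorines, further acidified by the nitrile, is removed by the hindered amide (fluorine-directed ortho-lithiation) and the aryllithium is methylated by SN2 on MeI; holding -78 °C suppresses LiF loss to an aryne and attack on the nitrile.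

Step 2
Reactants: 4 2,4,6-trihydroxybenzaldehyde
Product: 5 2,4,6-tris(benzyloxy)benzaldehyde
Conditions: BnBr (3.6 equiv), K2CO3 (5 equiv), DMF, 25 → 60 °C
Reagents that add atoms: benzyl bromide, BrCc1ccccc1
Why: Williamson ether synthesis; carbonate in DMF favours O-alkylation and the formyl group lowers ring nucleophilicity enough to hold back C-benzylation, while the two chelated ortho hydroxyls need the excess and the warming.

Step 3
Reactants: 3 2,4,6-trifluoro-3-methylbenzonitrile; 5 2,4,6-tris(benzyloxy)benzaldehyde
Product: 7 2,4,6-trifluoro-3-[hydroxy[2,4,6-tris(benzyloxy)phenyl]methyl]-5-methylbenzonitrile (racemic), via aryllithium 6 (not isolated)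
Conditions: LiN(iPr)2 (1.1 equiv), THF, -78 °C; then 5 in THF, -78 → -40 °C; aq. NH4Cl
Reagents that add atoms: none
Why: The only remaining ring C–H of 3 again lies between two fluorines, so lithiation is unambiguous, and the aryllithium adds 1,2 to the aldehyde; the carbinol centre forms racemic and is removed in step 4.

Step 4
Reactants: 7 2,4,6-trifluoro-3-[hydroxy[2,4,6-tris(benzyloxy)phenyl]methyl]-5-methylbenzonitrile
Product: 8 2,4,6-trifluoro-3-methyl-5-[[2,4,6-tris(benzyloxy)phenyl]methyl]benzonitrile
Conditions: Et3SiH (3 equiv), CF3CO2H (5 equiv), CH2Cl2, -20 → 0 °C
Reagents that add atoms: none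
Why: Ionic hydrogenation; acid ionises the doubly benzylic alcohol to a cation strongly stabilised by the three alkoxy groups of ring A, and the silane delivers hydride; aryl fluorides, nitrile and benzyl ethers are inert under these cold, brief conditions.

Step 5
Reactants: 8 2,4,6-trifluoro-3-methyl-5-[[2,4,6-tris(benzyloxy)phenyl]methyl]benzonitrile; 9 sodium methoxide
Product: 12 2,4,6-trimethoxy-3-methyl-5-[[2,4,6-tris(benzyloxy)phenyl]methyl]benzonitrile, via monomethoxy nitrile 10 (not isolated), via dimethoxy nitrile 11 (not isolated)
Conditions: NaOMe (8 equiv), MeOH/DMSO (1:3), 25 °C then 80 °C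
Reagents that add atoms: sodium methoxide (9), C[O-].[Na+]
Why: Methoxide adds to each C–F carbon to give a Meisenheimer anion whose charge is shared by C1, C3 and C5 and passed from C1 into the nitrile, and loss of fluoride restores the arene (addition–elimination); the closest known reaction type is alkoxide displacement of fluoride in polyfluorobenzonitriles. Fluoride is the right leaving group because addition is rate-limiting and the C–F carbon is the most electrophilic ring carbon. A methoxy group that has entered is meta to every carbon still bearing fluorine, so its lone pair pushes density onto C1, C3 and C5 and not onto the carbon under attack; it slows the later additions, together with crowding by the methyl and diarylmethyl groups, but does not block them, which is why the run is finished hot in a dipolar aprotic co-solvent. The nitrile is linear and keeps activating although it is flanked on both sides. No ring is closed and no stereocentre is formed. No regioselectivity is needed, because every order of displacement ends at 12. The chemoselectivity needed is ring carbon over nitrile carbon and over the doubly benzylic CH2: methoxide adds to the shielded nitrile only reversibly, and methoxide buffered by methanol is far too weak a base to deprotonate the diarylmethane. Benzyl ethers do not react with alkoxide.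

Step 6
Reactants: 12 2,4,6-trimethoxy-3-methyl-5-[[2,4,6-tris(benzyloxy)phenyl]methyl]benzonitrile
Product: 14 1-[2,4,6-trimethoxy-3-methyl-5-[[2,4,6-tris(benzyloxy)phenyl]methyl]phenyl]ethan-1-one, via magnesium ketiminate 13 (not isolated)
Conditions: MeMgBr (4 equiv), toluene/Et2O, 80 °C; then 2 M aq. HCl, THF, 50 °C
Reagents that add atoms: methylmagnesium bromide, C[Mg]Br; water, O
Why: Grignard addition to a nitrile stops at the magnesium ketiminate, which cannot take a second equivalent, and aqueous acid hydrolyses it to the methyl ketone; the ortho methoxy oxygens bind magnesium and guide the reagent to the hindered nitrile carbon, and heat in toluene supplies the rest.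

Step 7
Reactants: 14 1-[2,4,6-trimethoxy-3-methyl-5-[[2,4,6-tris(benzyloxy)phenyl]methyl]phenyl]ethan-1-one
Product: 15 1-[2,6-dihydroxy-4-methoxy-3-methyl-5-[(2,4,6-trihydroxyphenyl)methyl]phenyl]ethan-1-one
Conditions: BCl3 (10 equiv), C6HMe5 (6 equiv), CH2Cl2, -78 → 0 → 25 °C; MeOH, then H2O
Reagents that add atoms: none
Why: Lewis-acid ether cleavage; at low temperature BCl3 removes the aryl benzyl ethers while pentamethylbenzene traps the benzyl cations, so ring A is not C-benzylated, and on warming boron held by the acetyl oxygen removes the two flanking methyl groups through six-membered chelates; the methoxy group para to the acetyl group has no such assistance and should remain.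

Step 8
Reactants: 15 1-[2,6-dihydroxy-4-methoxy-3-methyl-5-[(2,4,6-trihydroxyphenyl)methyl]phenyl]ethan-1-one; 16 butanoyl chloride
Product: 17 1-[3-[(3-acetyl-2,4-dihydroxy-6-methoxy-5-methylphenyl)methyl]-2,4,6-trihydroxyphenyl]butan-1-one
Conditions: 16 (1.1 equiv), AlCl3 (6 equiv), CH2Cl2/PhNO2, 0 → 25 °C; ice-cold 1 M aq. HCl
Reagents that add atoms: butanoyl chloride (16), CCCC(=O)Cl
Why: Friedel–Crafts acylation; only ring A has open positions and the two are equivalent, the first acyl group deactivates the ring towards a second, and excess AlCl3 complexes the acetyl group and phenols of ring B, which should make heterolysis of the bridge towards a ring B benzylic cation unfavourable.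

Step 9
Reactants: 17 1-[3-[(3-acetyl-2,4-dihydroxy-6-methoxy-5-methylphenyl)methyl]-2,4,6-trihydroxyphenyl]butan-1-one; 18 1-bromo-3-methylbut-2-ene
Product: 19 1-[3-[(3-acetyl-2,4-dihydroxy-6-methoxy-5-methylphenyl)methyl]-2,4,6-trihydroxy-5-(3-methylbut-2-en-1-yl)phenyl]butan-1-one
Conditions: 18 (1.05 equiv), DBU (1.1 equiv), THF, 0 → 25 °C; dilute aq. citric acid work-up
Reagents that add atoms: 1-bromo-3-methylbut-2-ene (18), CC(C)=CCBr
Why: C-alkylation of a phenoxide by SN2 on the allylic bromide; the acylphloroglucinol ring A is the most acidic site, its only free ring carbon is the nucleophilic terminus of the vinylogous enolate, ring B has no free carbon, and one equivalent each of base and bromide limits O-alkylation and double alkylation.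

## Compound list

1 | 2,4,6-trifluorobenzonitrile | N#Cc1c(F)cc(F)cc1F | starting material
2 | (3-cyano-2,4,6-trifluorophenyl)lithium | N#Cc1c(F)cc(F)c([Li])c1F | intermediate (not isolated)
3 | 2,4,6-trifluoro-3-methylbenzonitrile | N#Cc1c(F)cc(F)c(C)c1F | intermediate
4 | 2,4,6-trihydroxybenzaldehyde | O=Cc1c(O)cc(O)cc1O | starting material
5 | 2,4,6-tris(benzyloxy)benzaldehyde | O=Cc1c(OCc2ccccc2)cc(OCc2ccccc2)cc1OCc1ccccc1 | intermediate
6 | (3-cyano-2,4,6-trifluoro-5-methylphenyl)lithium | N#Cc1c(F)c(C)c(F)c([Li])c1F | intermediate (not isolated)
7 | 2,4,6-trifluoro-3-[hydroxy[2,4,6-tris(benzyloxy)phenyl]methyl]-5-methylbenzonitrile (racemic) | N#Cc1c(F)c(C)c(F)c(C(O)c2c(OCc3ccccc3)cc(OCc3ccccc3)cc2OCc2ccccc2)c1F | intermediate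
8 | 2,4,6-trifluoro-3-methyl-5-[[2,4,6-tris(benzyloxy)phenyl]methyl]benzonitrile | N#Cc1c(F)c(C)c(F)c(Cc2c(OCc3ccccc3)cc(OCc3ccccc3)cc2OCc2ccccc2)c1F | intermediate
9 | sodium methoxide | C[O-].[Na+] | starting material
10 | 2,6-difluoro-4-methoxy-3-methyl-5-[[2,4,6-tris(benzyloxy)phenyl]methyl]benzonitrile | N#Cc1c(F)c(C)c(OC)c(Cc2c(OCc3ccccc3)cc(OCc3ccccc3)cc2OCc2ccccc2)c1F | intermediate (not isolated)
11 | 2-fluoro-4,6-dimethoxy-5-methyl-3-[[2,4,6-tris(benzyloxy)phenyl]methyl]benzonitrile | N#Cc1c(OC)c(C)c(OC)c(Cc2c(OCc3ccccc3)cc(OCc3ccccc3)cc2OCc2ccccc2)c1F | intermediate (not isolated)
12 | 2,4,6-trimethoxy-3-methyl-5-[[2,4,6-tris(benzyloxy)phenyl]methyl]benzonitrile | N#Cc1c(OC)c(C)c(OC)c(Cc2c(OCc3ccccc3)cc(OCc3ccccc3)cc2OCc2ccccc2)c1OC | intermediate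
13 | bromomagnesium ketiminate of 14 (N-bromomagnesio 1-arylethan-1-imine) | CC(=N[Mg]Br)c1c(OC)c(C)c(OC)c(Cc2c(OCc3ccccc3)cc(OCc3ccccc3)cc2OCc2ccccc2)c1OC | intermediate (not isolated)
14 | 1-[2,4,6-trimethoxy-3-methyl-5-[[2,4,6-tris(benzyloxy)phenyl]methyl]phenyl]ethan-1-one | CC(=O)c1c(OC)c(C)c(OC)c(Cc2c(OCc3ccccc3)cc(OCc3ccccc3)cc2OCc2ccccc2)c1OC | intermediate
15 | 1-[2,6-dihydroxy-4-methoxy-3-methyl-5-[(2,4,6-trihydroxyphenyl)methyl]phenyl]ethan-1-one | CC(=O)c1c(O)c(C)c(OC)c(Cc2c(O)cc(O)cc2O)c1O | intermediate
16 | butanoyl chloride | CCCC(=O)Cl | starting material
17 | 1-[3-[(3-acetyl-2,4-dihydroxy-6-methoxy-5-methylphenyl)methyl]-2,4,6-trihydroxyphenyl]butan-1-one | CCCC(=O)c1c(O)cc(O)c(Cc2c(O)c(C(C)=O)c(O)c(C)c2OC)c1O | intermediate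
18 | 1-bromo-3-methylbut-2-ene | CC(C)=CCBr | starting material
19 | 1-[3-[(3-acetyl-2,4-dihydroxy-6-methoxy-5-methylphenyl)methyl]-2,4,6-trihydroxy-5-(3-methylbut-2-en-1-yl)phenyl]butan-1-one (no stereocentre) | CCCC(=O)c1c(O)c(CC=C(C)C)c(O)c(Cc2c(O)c(C(C)=O)c(O)c(C)c2OC)c1O | target

## Step count and risk

Total: 9 steps. Longest linear sequence: 8 steps (1 → 19 through steps 1, 3, 4, 5, 6, 7, 8 and 9); step 2 is the one-step side branch that supplies 5.

Least certain steps:

**Step 5 (key step).** The most likely failure is stalling after two displacements, because the third C–F carbon sits on a ring that is now richer in electrons and crowded. On prolonged heating this would be accompanied by addition of methoxide to the nitrile or by base-induced degradation at the doubly benzylic CH2. The fallback moves the same threefold displacement onto the simpler ring before the bridge exists, where there is no bulky neighbour, no acidic CH2 and no benzyl ether, so harsher conditions are tolerable. It sets out from 3: NaOMe in MeOH/DMSO at 80–100 °C should give 2,4,6-trimethoxy-3-methylbenzonitrile F1. N-Bromosuccinimide in MeCN brominates its single ring C–H to 3-bromo-2,4,6-trimethoxy-5-methylbenzonitrile F2. Bromine–magnesium exchange with iPrMgCl·LiCl in THF and addition to 5 gives the racemic carbinol 3-[hydroxy[2,4,6-tris(benzyloxy)phenyl]methyl]-2,4,6-trimethoxy-5-methylbenzonitrile F3. Et3SiH/CF3CO2H then reduces F3 to 12, where the route is rejoined.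

**Step 3.** The fluorinated aryllithium may decompose (loss of LiF to an aryne, attack on the nitrile of a second molecule) faster than it adds to the hindered aldehyde, which three alkoxy groups make a poor electrophile. The fallback reverses the roles of the two rings. It sets out from 3: lithiation as before and quenching with DMF gives 3-formyl-2,4,6-trifluoro-5-methylbenzonitrile F4. This electron-poor aldehyde is then used in a reductive Friedel–Crafts alkylation of purchased 1,3,5-tris(benzyloxy)benzene F5 (CF3CO2H, Et3SiH, CH2Cl2, 0 °C, arene added slowly to limit triarylmethane formation). This should give 8 directly, so the route is rejoined at 8 and compounds 5 and 7 are bypassed.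

**Step 6.** Addition to the doubly ortho-substituted nitrile may be sluggish, the Grignard reagent may displace an ortho methoxy group by chelation-assisted ipso substitution, or hydrolysis of the hindered ketimine may be incomplete. The fallback builds the ketone in three conventional operations from 12. iBu2AlH in toluene at -78 → 0 °C with acidic work-up gives 2,4,6-trimethoxy-3-methyl-5-[[2,4,6-tris(benzyloxy)phenyl]methyl]benzaldehyde F6. MeMgBr in THF at 0 °C gives the racemic alcohol 1-[2,4,6-trimethoxy-3-methyl-5-[[2,4,6-tris(benzyloxy)phenyl]methyl]phenyl]ethan-1-ol F7. Dess–Martin periodinane in CH2Cl2 oxidises F7 to 14, where the route is rejoined.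

**Step 7.** Two processes threaten this step. Benzyl cations may alkylate the very nucleophilic ring A despite the scavenger. Separately, the methyl ether cleavage may be imperfectly differentiated: the second flanking methyl group may be removed incompletely, or the para methyl group may be lost, because all three methoxy groups are twisted out of the ring plane by two ortho neighbours and are therefore unusually basic. The fallback separates the two tasks and sets out from 14. Hydrogenolysis (H2, Pd/C, EtOAc/MeOH) removes the benzyl groups without any cation and gives 1-[2,4,6-trimethoxy-3-methyl-5-[(2,4,6-trihydroxyphenyl)methyl]phenyl]ethan-1-one F8. Treatment of F8 with 16 and excess AlCl3 (CH2Cl2/PhNO2, 25 → 40 °C) then acylates ring A and strips the two methyl ethers held in aluminium chelates by the acetyl group in one operation, rejoining the route at 17.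

**Step 8.** Strong Lewis acid may cut or scramble the CH2 bridge (ipso protonation of ring A with departure of a ring B benzylic cation), and O-acylation or double acylation may compete. The fallback replaces the acyl chloride and AlCl3 by a Houben–Hoesch reaction and sets out from 15. Butanenitrile, ZnCl2 and HCl gas in Et2O at 0 °C should precipitate the ketiminium salt 1-[3-[(3-acetyl-2,4-dihydroxy-6-methoxy-5-methylphenyl)methyl]-2,4,6-trihydroxyphenyl]butan-1-iminium chloride F9. This takes the product out of the acidic medium and cannot react a second time. Warm water hydrolyses F9 to 17, where the route is rejoined.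

**Step 9.** Alkylation may go to oxygen, or twice to carbon with dearomatisation, and base may trigger fragmentation at the bridge through a quinone methide. The fallback changes the polarity of the prenyl donor from an alkyl halide under base to a cation under mild acid. It sets out from 17: 2-methylbut-3-en-2-ol and BF3·OEt2 in 1,4-dioxane at 25 °C, stopped early to limit chroman formation, give 19 directly, so no new compound lies on the way.

## Further compounds

F1 | step 5 | 2,4,6-trimethoxy-3-methylbenzonitrile | N#Cc1c(OC)cc(OC)c(C)c1OC
F2 | step 5 | 3-bromo-2,4,6-trimethoxy-5-methylbenzonitrile | N#Cc1c(OC)c(Br)c(OC)c(C)c1OC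
F3 | step 5 | 3-[hydroxy[2,4,6-tris(benzyloxy)phenyl]methyl]-2,4,6-trimethoxy-5-methylbenzonitrile (racemic) | N#Cc1c(OC)c(C)c(OC)c(C(O)c2c(OCc3ccccc3)cc(OCc3ccccc3)cc2OCc2ccccc2)c1OC
F4 | step 3 | 3-formyl-2,4,6-trifluoro-5-methylbenzonitrile | N#Cc1c(F)c(C)c(F)c(C=O)c1F
F5 | step 3 | 1,3,5-tris(benzyloxy)benzene | c1ccc(COc2cc(OCc3ccccc3)cc(OCc3ccccc3)c2)cc1
F6 | step 6 | 2,4,6-trimethoxy-3-methyl-5-[[2,4,6-tris(benzyloxy)phenyl]methyl]benzaldehyde | O=Cc1c(OC)c(C)c(OC)c(Cc2c(OCc3ccccc3)cc(OCc3ccccc3)cc2OCc2ccccc2)c1OC
F7 | step 6 | 1-[2,4,6-trimethoxy-3-methyl-5-[[2,4,6-tris(benzyloxy)phenyl]methyl]phenyl]ethan-1-ol (racemic) | CC(O)c1c(OC)c(C)c(OC)c(Cc2c(OCc3ccccc3)cc(OCc3ccccc3)cc2OCc2ccccc2)c1OC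
F8 | step 7 | 1-[2,4,6-trimethoxy-3-methyl-5-[(2,4,6-trihydroxyphenyl)methyl]phenyl]ethan-1-one | CC(=O)c1c(OC)c(C)c(OC)c(Cc2c(O)cc(O)cc2O)c1OC
F9 | step 8 | 1-[3-[(3-acetyl-2,4-dihydroxy-6-methoxy-5-methylphenyl)methyl]-2,4,6-trihydroxyphenyl]butan-1-iminium chloride | CCCC(=[NH2+])c1c(O)cc(O)c(Cc2c(O)c(C(C)=O)c(O)c(C)c2OC)c1O.[Cl-]
F0 | step 9 | none | none
A1 | alternative 1 | 1-[3-[(3-acetyl-2,4-bis(benzyloxy)-6-methoxy-5-methylphenyl)methyl]-2,4,6-trihydroxyphenyl]butan-1-one | CCCC(=O)c1c(O)cc(O)c(Cc2c(OCc3ccccc3)c(C(C)=O)c(OCc3ccccc3)c(C)c2OC)c1O
A2 | alternative 1 | methyl 2-[(3-acetyl-2,4-bis(benzyloxy)-6-methoxy-5-methylphenyl)methyl]-3,5,7-trioxodecanoate (racemic) | COC(=O)C(Cc1c(OCc2ccccc2)c(C(C)=O)c(OCc2ccccc2)c(C)c1OC)C(=O)CC(=O)CC(=O)CCC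
A3 | alternative 2 | 1-[3-[[3-acetyl-6-methoxy-2,4-bis(methoxymethoxy)-5-methylphenyl]methyl]-6-hydroxy-2,4-bis(methoxymethoxy)phenyl]butan-1-one | CCCC(=O)c1c(O)cc(OCOC)c(Cc2c(OCOC)c(C(C)=O)c(OCOC)c(C)c2OC)c1OCOC
A4 | alternative 2 | 4-[[3-acetyl-6-methoxy-2,4-bis(methoxymethoxy)-5-methylphenyl]methyl]-3,5-bis(methoxymethoxy)-2-(trimethylsilyl)phenyl trifluoromethanesulfonate | C[Si](C)(C)c1c(OS(=O)(=O)C(F)(F)F)cc(OCOC)c(Cc2c(OCOC)c(C(C)=O)c(OCOC)c(C)c2OC)c1OCOC
A5 | alternative 2 | butanoic acid | CCCC(=O)O
A6 | alternative 3 | 5-ethoxy-3-methoxy-2-methyl-4-[[2,4,6-tris(benzyloxy)phenyl]methyl]phenol | CCOc1cc(O)c(C)c(OC)c1Cc1c(OCc2ccccc2)cc(OCc2ccccc2)cc1OCc1ccccc1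
A7 | alternative 3 | 3-ethoxy-2-[[2,4,6-tris(benzyloxy)phenyl]methyl]cyclobut-2-en-1-one | CCOC1=C(Cc2c(OCc3ccccc3)cc(OCc3ccccc3)cc2OCc2ccccc2)C(=O)C1
A8 | alternative 3 | 1-methoxyprop-1-yne | CC#COC
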